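**Assumption:** the target is the open hydroxy-ketone as drawn. Ring numbering used throughout: O1, C2 (trimethoxyphenyl), C3 (CH2OH), C4 (aroyl), C5 (CH2). The SMILES decodes to (2S,3R,4R), i.e. 2,3-trans / 3,4-cis. This route is a paper design; nothing here has been run.

## Retrosynthetic overview

1. Magnone B ⇒ cyclic aryl enone 8 by one-step radical conjugate hydroxymethylation with methanol; attack anti to the C2 aryl sets C3, kinetic α-protonation sets C4 (3,4-cis). No protecting groups.
2. Enone 8 ⇒ vinyl triflate 5 + CO + arylboronic acid 6 (carbonylative Suzuki, so no aryl-metal addition to a lactone, amide or aldehyde).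
3. Triflate 5 ⇒ ketone 4 ⇒ 4-methylene-THF 3 (regioselective enol triflation; ozonolysis).
4. 3 ⇒ 3,4,5-trimethoxybenzaldehyde 1 + TMM donor 2 by Pd-catalysed asymmetric [3+2] cycloaddition. This forms the only ring (the THF) first and sets C2, the sole source of absolute configuration.

## Route

**Step 1**
Reactants: 1, 3,4,5-trimethoxybenzaldehyde; 2, 2-[(trimethylsilyl)methyl]allyl acetate
Product: 3, (S)-4-methylene-2-(3,4,5-trimethoxyphenyl)tetrahydrofuran
Conditions: Pd(dba)2 (5 mol%), chiral phosphoramidite L* (10 mol%, enantiomer that gives the S adduct), toluene, rt–50 °C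
Reagents that add atoms: 2-[(trimethylsilyl)methyl]allyl acetate, CC(=O)OCC(=C)C[Si](C)(C)C (delivers the C4H6 unit)
Why: Pd-catalysed asymmetric trimethylenemethane [3+2] cycloaddition to an aryl aldehyde; the zwitterionic Pd–TMM adds to one aldehyde face under ligand control (sets C2 as S) and the alkoxide closes onto the π-allyl.

**Step 2**
Reactants: 3, (S)-4-methylene-2-(3,4,5-trimethoxyphenyl)tetrahydrofuran
Product: 4, (S)-5-(3,4,5-trimethoxyphenyl)dihydrofuran-3(2H)-one
Conditions: O3, CH2Cl2/MeOH, −78 °C (Sudan Red 7B end-point); then Me2S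
Reagents that add atoms: ozone, [O-][O+]=O
Why: Ozonolysis of the 1,1-disubstituted alkene is much faster than attack on the trimethoxyarene when stopped at the indicator end-point; the stereocentre is not involved.

**Step 3**
Reactants: 4, (S)-5-(3,4,5-trimethoxyphenyl)dihydrofuran-3(2H)-one
Product: 5, (S)-5-(3,4,5-trimethoxyphenyl)-2,5-dihydrofuran-3-yl trifluoromethanesulfonate
Conditions: LiHMDS added to 4 + PhNTf2 (in situ trap), THF, −78 → 0 °C
Reagents that add atoms: N-phenyl-bis(trifluoromethanesulfonimide), O=S(=O)(N(c1ccccc1)S(=O)(=O)C(F)(F)F)C(F)(F)F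
Why: Kinetic enolisation/O-triflation occurs at the α-CH2 away from the ring oxygen, as in the standard preparation of 2,5-dihydrofuran-3-yl triflate from tetrahydrofuran-3-one; the 5-ring geometry disfavours E1cB opening at −78 °C, so C2 is retained.

**Step 4**
Reactants: 5, the vinyl triflate; 6, 3,4-dimethoxyphenylboronic acid; 7, carbon monoxide
Product: 8, (S)-(3,4-dimethoxyphenyl)[5-(3,4,5-trimethoxyphenyl)-2,5-dihydrofuran-3-yl]methanone
Conditions: PdCl2(dppf) (5 mol%), K2CO3, CO (1 atm), anisole, 60–80 °C
Reagents that add atoms: carbon monoxide, [C-]#[O+]; 3,4-dimethoxyphenylboronic acid, COc1ccc(B(O)O)cc1OC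
Why: Carbonylative Suzuki–Miyaura coupling (oxidative addition of the vinyl triflate, CO insertion to acyl-Pd, transmetalation, reductive elimination) installs the aroyl group; no new stereocentre.

**Step 5 (key step)**
Reactants: 8, the enone; 9, methanol
Product: 10, Magnone B, (3,4-dimethoxyphenyl)[(3R,4R,5S)-4-(hydroxymethyl)-5-(3,4,5-trimethoxyphenyl)tetrahydrofuran-3-yl]methanone (= 2S,3R,4R in the numbering above)
Conditions: Ir[dF(CF3)ppy]2(dtbbpy)PF6 (1 mol%), quinuclidine (10 mol%), Bu4N·H2PO4 (25 mol%), MeCN/MeOH, blue LEDs, rt; neutral work-up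
Reagents that add atoms: methanol, CO
Why: Proposed new method: quinuclidine radical cation (from Ir* oxidation) abstracts the phosphate-H-bonded α-C–H of methanol; the nucleophilic •CH2OH adds in Giese fashion to the β-carbon C3 anti to the C2 aryl (2,3-trans); Ir(II) reduces the α-keto radical to the exocyclic enol(ate), which is protonated at C4 on the face away from the new CH2OH, giving the 3,4-cis ketone (kinetic ketonisation of an exocyclic aroyl enol; the cis isomer can also rest as its bicyclic hemiketal). Closest known chemistry: photoredox/HAT α-C–H alkylation of alcohols with Michael acceptors, and photochemical addition of methanol to cyclic enones.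

## Compound list

1 | 3,4,5-trimethoxybenzaldehyde | COc1cc(C=O)cc(OC)c1OC | starting material
2 | 2-[(trimethylsilyl)methyl]allyl acetate | CC(=O)OCC(=C)C[Si](C)(C)C | starting material
3 | (S)-4-methylene-2-(3,4,5-trimethoxyphenyl)tetrahydrofuran | C=C1CO[C@H](c2cc(OC)c(OC)c(OC)c2)C1 | intermediate
4 | (S)-5-(3,4,5-trimethoxyphenyl)dihydrofuran-3(2H)-one | O=C1CO[C@H](c2cc(OC)c(OC)c(OC)c2)C1 | intermediate
5 | (S)-5-(3,4,5-trimethoxyphenyl)-2,5-dihydrofuran-3-yl triflate | O=S(=O)(OC1=C[C@@H](c2cc(OC)c(OC)c(OC)c2)OC1)C(F)(F)F | intermediate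
6 | 3,4-dimethoxyphenylboronic acid | COc1ccc(B(O)O)cc1OC | starting material
7 | carbon monoxide | [C-]#[O+] | starting material
8 | (S)-(3,4-dimethoxyphenyl)[5-(3,4,5-trimethoxyphenyl)-2,5-dihydrofuran-3-yl]methanone | COc1ccc(C(=O)C2=C[C@@H](c3cc(OC)c(OC)c(OC)c3)OC2)cc1OC | intermediate
9 | methanol | CO | starting material
10 | Magnone B | COc1ccc(C(=O)[C@H]2CO[C@H](c3cc(OC)c(OC)c(OC)c3)[C@H]2CO)cc1OC | target

## Summary

Total steps: 5. Longest linear sequence: 5 (fully linear from 1).

Three steps most likely to fail, each with a fallback that changes the approach: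

1. **Step 5.** Risks are competing HAT at the substrate's C2–H, low conversion, or poor cis selectivity at C4. Fallback: a polar hydroxymethyl-anion equivalent. Cu-catalysed 1,4-addition of (iPrO)Me2SiCH2MgCl with TMSCl trapping, low-temperature protonation of the silyl enol ether, then Tamao–Fleming oxidation (KF, KHCO3, H2O2). If the C4 epimer still dominates, dehydrate the hydroxy ketone to the fused bicyclic enol ether and rehydrate, which can only return the cis isomer.
2. **Step 3.** Risks are enolisation toward the O–CH2 side, or E1cB ring-opening that racemises C2. Fallback: build enone 8 by ring-closing metathesis instead. O-alkylate (S)-1-(3,4,5-trimethoxyphenyl)prop-2-en-1-ol (from 1 + vinylMgBr, then lipase or Sharpless kinetic resolution) with 2-(bromomethyl)-1-(3,4-dimethoxyphenyl)prop-2-en-1-one, then Grubbs II RCM. This fixes the alkene position unambiguously and also replaces steps 1–4.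
3. **Step 4.** Risks are direct, non-carbonylative Suzuki coupling, or base-induced γ-deprotonation at C2 leading to racemisation or alkene migration. Fallback: a base-free two-step sequence. Nozaki–Hiyama–Kishi coupling of triflate 5 with 3,4-dimethoxybenzaldehyde (CrCl2/cat. NiCl2), then MnO2 oxidation of the resulting allylic/benzylic alcohol to 8.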